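| flask | substrate | remark | time |
|---|---|---|---|
| south-west | 0.013 M | run made earlier |  |
| south-east | 0.030 M | run made earlier |  |
| flask | 0.020 M |  | 5.0 h |

| run | time / h | target / % | isomer of the product / % |
|---|---|---|---|
| south-west | 0.250 | 14.1 | 6.0 |
| south-west | 0.417 | 26.4 | 9.3 |
| south-west | 0.667 | 37.9 | 15.4 |
| south-west | 1.00 | 51.7 | 18.6 |
| south-west | 2.00 | 62.2 | 24.2 |
| south-west | 3.00 | 65.3 | 24.7 |
| south-east | 0.500 | 30.1 | 11.8 |
| south-east | 1.00 | 50.4 | 20.2 |
| south-east | 1.50 | 57.1 | 23.9 |
| south-east | 2.00 | 60.4 | 24.6 |
| south-east | 2.50 | 64.4 | 25.8 |
| south-east | 3.00 | 65.0 | 24.8 |

(each reading ± 1 percentage point)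

- percent here means substrate units held: one idle adduct counts as two
- what is said of target includes idle adduct
- the analysis behind the earlier runs scatters by 1 percentage point, standard deviation
- steps that have been proposed: substrate -> intermediate; intermediate <-> isomer of the product; substrate + target <-> idle adduct; intermediate <-> target
- in an amount of target, one idle adduct counts as one target

* share of target in target plus isomer of the product at 8.0 min
* share of target in target plus isomer of the product at 50 min
* share of target in target plus isomer of the product at 5.0 h

We begin with a simple division: at each reading, target over target plus isomer of the product, which we call the share. If both products grow from one intermediate, each in proportion to c(intermediate) and neither going back, their gains keep one proportion, the selectivity factor. Summed over time, c(target)/c(isomer of the product) then equals that proportion from the first moment, however c(intermediate) rises and falls, and the share is flat.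

Turned round, a share moving steadily through a run needs its first readings to stand apart from its last. The first readings of both runs pooled give 71.3% and the last give 72.5%. That is a gap of 1.2 percentage points, where one reading scatters by 1 point. The last readings at 0.013 M and 0.030 M give 72.6% and 72.4%. One idle adduct counts as one target, so binding target does not lower the counted amount.

For the flask at 0.020 M we therefore commit to 72.2%, the pooled share of these four readings, at each asked time. The time 8.0 min lies before any reading, so there we lean on the rule.

The forecast gave 71.5%, 71.8% and 72%, reasoning: “Kinetic selectivity therefore matches the equilibrium ratio within noise”.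

The flask gives 71.3%, 71.7% and 71.5%. At 0.500 h it held 16.4% as idle adduct, and the shares at 8.0 min and 50 min, on either side of that time, differ by 0.40 points. Our 72.2%, a share read off scattered readings, stands 0.70 points above the flask at 5.0 h.

    substrate → intermediate (k = 0.0540 /min)
    intermediate ⇌ isomer of the product (K = 2.90, k = 0.0130 /min)
    substrate + target ⇌ idle adduct, settled at all times (K = 120 /M)
    intermediate ⇌ target (K = 7.20, k = 0.0320 /min)

For the neighbour flask charged with 0.0050 M, below both runs, our estimate of the share at 5.0 h is again 72.2%. The computed neighbour flask gives 71.3%.

Readings and results are simulated on assumed constants; noise was put on by code.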